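**Plan**
1. Retrosynthesis: ring C is cut at O1–C8a (aryl ether) and at C2–C3 (aldol bond). This gives an aryl methyl ketone (C3–C4–C4a–C8a, with Cl on C8a) and 4-silyloxybenzaldehyde (C2=O1). The two C-prenyl bonds at C6 and C8 are then cut back to the dibromide of 2-chloro-4-hydroxyacetophenone.
2. Enabling feature: the C4 carbonyl is α to C3 and, through C4a, ortho to C8a of ring A. One ketone therefore makes C3 a carbon nucleophile (enol silane) and C8a–Cl an activated aryl electrophile; the aldehyde C2=O1 is the matching electrophile/nucleophile pair.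
3. Forward: ring A is bought. Bromination at both positions ortho to the 7-OH, twofold prenyl coupling, O-silylation and enol silane formation follow. Ring C (the pyranone) is then closed in one flask by aldol addition and C–O coupling, and desilylation ends the route.
4. Stereochemistry: C2 (S) is set by the chiral acid in the Mukaiyama aldol (Si-face attack on the aldehyde). It is retained because the C2–O1 bond comes intact from the aldehyde and no later step breaks a bond at C2.

Key step: step 5

Remark (assumption on the chemistry): the antipode of the chiral acid in step 5 is taken to be the one whose sense of induction gives Si-face attack on the aldehyde, i.e. the (S)-carbinol.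

**Step 1**
Reactants: 1 1-(2-chloro-4-hydroxyphenyl)ethan-1-one
Product: 2 1-(3,5-dibromo-2-chloro-4-hydroxyphenyl)ethan-1-one
Conditions: NBS (2.1 equiv), NH4OAc (10 mol%), MeCN, 0 °C → rt
Reagents that add atoms: N-bromosuccinimide, O=C1CCC(=O)N1Br
Why: Electrophilic aromatic bromination in which the 4-OH directs to its two ortho positions (its para position carries the acetyl group), the phenol ring reacting faster than the acetyl enol under these near-neutral conditions.

**Step 2**
Reactants: 2 1-(3,5-dibromo-2-chloro-4-hydroxyphenyl)ethan-1-one; 3 4,4,5,5-tetramethyl-2-(3-methylbut-2-en-1-yl)-1,3,2-dioxaborolane (2.6 equiv)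
Product: 4 1-[2-chloro-4-hydroxy-3,5-bis(3-methylbut-2-en-1-yl)phenyl]ethan-1-one
Conditions: Pd(dppf)Cl2·CH2Cl2 (8 mol%), K2CO3, THF/H2O, 70 °C; aq. HCl work-up
Reagents that add atoms: none
Why: Twofold Suzuki–Miyaura coupling of an allylic boronate, in which Pd should insert into the two C–Br bonds in preference to the hindered C–Cl bond and deliver the prenyl group at its primary carbon, because reductive elimination occurs from the less hindered σ-allyl isomer.

**Step 3**
Reactants: 4 1-[2-chloro-4-hydroxy-3,5-bis(3-methylbut-2-en-1-yl)phenyl]ethan-1-one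
Product: 5 1-{4-[(tert-butyldimethylsilyl)oxy]-2-chloro-3,5-bis(3-methylbut-2-en-1-yl)phenyl}ethan-1-one
Conditions: TBSCl (1.5 equiv), imidazole, DMF, rt
Reagents that add atoms: tert-butyldimethylsilyl chloride, CC(C)(C)[Si](C)(C)Cl
Why: Standard phenol silylation; the silyl ether carries no acetal (safe in the acid-catalysed aldol), keeps the phenol from competing as a nucleophile in the C–O coupling and is later removed by fluoride.

**Step 4**
Reactants: 5 1-{4-[(tert-butyldimethylsilyl)oxy]-2-chloro-3,5-bis(3-methylbut-2-en-1-yl)phenyl}ethan-1-one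
Product: 6 tert-butyl{3-chloro-2,6-bis(3-methylbut-2-en-1-yl)-4-[1-(trimethylsilyloxy)ethenyl]phenoxy}dimethylsilane
Conditions: LiHMDS (1.2 equiv), TMSCl (1.5 equiv, internal quench), THF, −78 → 0 °C; pentane, filtration, used without chromatography
Reagents that add atoms: chlorotrimethylsilane, C[Si](C)(C)Cl
Why: O-silylation of the kinetic lithium enolate; the acetyl group is the only enolisable site, so there is no regiochemical question, and the ring has no hydrogen ortho to Cl from which an aryne could form.

**Step 5**
Reactants: 6 tert-butyl{3-chloro-2,6-bis(3-methylbut-2-en-1-yl)-4-[1-(trimethylsilyloxy)ethenyl]phenoxy}dimethylsilane; 7 4-[(tert-butyldimethylsilyl)oxy]benzaldehyde (1.2 equiv)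
Product: 10 (2S)-7-[(tert-butyldimethylsilyl)oxy]-2-{4-[(tert-butyldimethylsilyl)oxy]phenyl}-6,8-bis(3-methylbut-2-en-1-yl)-2,3-dihydro-4H-chromen-4-one, via O-trimethylsilyl aldol 8 (not isolated), via free aldol 9 (not isolated)
Conditions: (i) chiral BINOL-derived N-triflyl thiophosphoramide (2 mol%, antipode per remark), toluene, −78 → −60 °C; (ii) MeOH, −20 → 0 °C, then volatiles removed in vacuo; (iii) RockPhos Pd G3 (5 mol%), K3PO4, toluene, 65 °C
Reagents that add atoms: none
Why: The chiral Brønsted acid activates aldehyde 7, the enol silane attacks its Si face through C3 (Mukaiyama aldol) and the silyl group passes to the new oxygen, so that C2–C3 is made and O1 is stored as silyl ether 8, which cannot undergo retro-aldol cleavage; methanolysis frees alcohol 9, Pd(0) then inserts into the C8a–Cl bond (activated by the ortho C4 ketone), the alcohol is deprotonated on palladium and C–O reductive elimination gives the aryl ether. The closest known reaction types are the chiral-acid-catalysed Mukaiyama aldol of aryl methyl ketone enol silanes with aromatic aldehydes and the Pd-catalysed intramolecular etherification of aryl halides with secondary alcohols (chroman synthesis), run here in sequence in one flask as a formal oxa-[4+2] annulation. Ring C, the only ring formed, closes by reductive elimination from a seven-membered aryl(alkoxo)palladacycle (Pd, C8a, C4a, C4, C3, C2, O1), which contracts to the six-membered pyranone (a 6-exo closure at C8a). The only new stereocentre, C2, is controlled by the catalyst in the aldol (enantioface selection on the aldehyde) and is carried through with retention, because neither later stage breaks a bond at C2. The step needs O-arylation to win over β-hydride elimination, retro-aldol cleavage and dehydration of the β-hydroxy ketone: the bulky biaryl phosphine speeds C–O reductive elimination, the base is an insoluble weak phosphate so that no free alkoxide is present, and both phenols are silylated and cannot compete as nucleophiles.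

**Step 6**
Reactants: 10 (2S)-7-[(tert-butyldimethylsilyl)oxy]-2-{4-[(tert-butyldimethylsilyl)oxy]phenyl}-6,8-bis(3-methylbut-2-en-1-yl)-2,3-dihydro-4H-chromen-4-one
Product: 11 (2S)-7-hydroxy-2-(4-hydroxyphenyl)-6,8-bis(3-methylbut-2-en-1-yl)-2,3-dihydro-4H-chromen-4-one
Conditions: TBAF (2.5 equiv), AcOH (3 equiv), THF, 0 °C → rt
Reagents that add atoms: none
Why: Fluoride-driven cleavage of both aryl silyl ethers (strong Si–F bond); the acetic acid buffer keeps the phenols protonated, so the base-labile C2 centre is not opened by a retro-oxa-Michael pathway and the prenyl groups see no strong acid.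

**Compound list**
1 | 1-(2-chloro-4-hydroxyphenyl)ethan-1-one | CC(=O)c1ccc(O)cc1Cl | starting material
2 | 1-(3,5-dibromo-2-chloro-4-hydroxyphenyl)ethan-1-one | CC(=O)c1cc(Br)c(O)c(Br)c1Cl | intermediate
3 | 4,4,5,5-tetramethyl-2-(3-methylbut-2-en-1-yl)-1,3,2-dioxaborolane | CC(C)=CCB1OC(C)(C)C(C)(C)O1 | starting material
4 | 1-[2-chloro-4-hydroxy-3,5-bis(3-methylbut-2-en-1-yl)phenyl]ethan-1-one | CC(=O)c1cc(CC=C(C)C)c(O)c(CC=C(C)C)c1Cl | intermediate
5 | 1-{4-[(tert-butyldimethylsilyl)oxy]-2-chloro-3,5-bis(3-methylbut-2-en-1-yl)phenyl}ethan-1-one | CC(=O)c1cc(CC=C(C)C)c(O[Si](C)(C)C(C)(C)C)c(CC=C(C)C)c1Cl | intermediate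
6 | tert-butyl{3-chloro-2,6-bis(3-methylbut-2-en-1-yl)-4-[1-(trimethylsilyloxy)ethenyl]phenoxy}dimethylsilane | C=C(O[Si](C)(C)C)c1cc(CC=C(C)C)c(O[Si](C)(C)C(C)(C)C)c(CC=C(C)C)c1Cl | intermediate
7 | 4-[(tert-butyldimethylsilyl)oxy]benzaldehyde | O=Cc1ccc(O[Si](C)(C)C(C)(C)C)cc1 | starting material
8 | (3S)-1-{4-[(tert-butyldimethylsilyl)oxy]-2-chloro-3,5-bis(3-methylbut-2-en-1-yl)phenyl}-3-{4-[(tert-butyldimethylsilyl)oxy]phenyl}-3-[(trimethylsilyl)oxy]propan-1-one | C[Si](C)(C)O[C@H](c1ccc(O[Si](C)(C)C(C)(C)C)cc1)CC(=O)c1cc(CC=C(C)C)c(O[Si](C)(C)C(C)(C)C)c(CC=C(C)C)c1Cl | intermediate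
9 | (3S)-1-{4-[(tert-butyldimethylsilyl)oxy]-2-chloro-3,5-bis(3-methylbut-2-en-1-yl)phenyl}-3-{4-[(tert-butyldimethylsilyl)oxy]phenyl}-3-hydroxypropan-1-one | O[C@H](c1ccc(O[Si](C)(C)C(C)(C)C)cc1)CC(=O)c1cc(CC=C(C)C)c(O[Si](C)(C)C(C)(C)C)c(CC=C(C)C)c1Cl | intermediate
10 | (2S)-7-[(tert-butyldimethylsilyl)oxy]-2-{4-[(tert-butyldimethylsilyl)oxy]phenyl}-6,8-bis(3-methylbut-2-en-1-yl)-2,3-dihydro-4H-chromen-4-one | CC(C)=CCc1cc2c(c(CC=C(C)C)c1O[Si](C)(C)C(C)(C)C)O[C@H](c1ccc(O[Si](C)(C)C(C)(C)C)cc1)CC2=O | intermediate
11 | (2S)-7-hydroxy-2-(4-hydroxyphenyl)-6,8-bis(3-methylbut-2-en-1-yl)-2,3-dihydro-4H-chromen-4-one | CC(C)=CCc1cc2c(c(CC=C(C)C)c1O)O[C@H](c1ccc(O)cc1)CC2=O | target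

Total step count: 6. Longest linear sequence: 6 steps (1 → 2 → 4 → 5 → 6 → 10 → 11).

**Steps most likely to fail**

Step 5 (key step). In the palladium stage the β-hydroxy ketone may dehydrate or undergo retro-aldol cleavage under base, or the palladium alkoxide may undergo β-hydride elimination instead of C–O reductive elimination. Residues of the aldol stage may also slow the catalyst, and reversible base-induced opening of the pyranone ring would erode the enantiomeric purity. The fallback avoids any β-hydroxy ketone and sets C2 by conjugate arylation. It sets out from 5: formylation with ethyl formate and NaH in THF should give the hydroxymethylene ketone 1-{4-[(tert-butyldimethylsilyl)oxy]-2-chloro-3,5-bis(3-methylbut-2-en-1-yl)phenyl}-3-hydroxyprop-2-en-1-one F1. Copper-catalysed intramolecular O-arylation (CuI, 1,10-phenanthroline, K3PO4, toluene, 100 °C) should close it to the chromone 7-[(tert-butyldimethylsilyl)oxy]-6,8-bis(3-methylbut-2-en-1-yl)-4H-chromen-4-one F2. A rhodium(I)-catalysed enantioselective 1,4-addition of {4-[(tert-butyldimethylsilyl)oxy]phenyl}boronic acid (chiral diene or bisphosphine ligand, the antipode that gives 2S; toluene/H2O) then leads to 10, where the route is rejoined.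

Step 2. The prenyl boronate may couple through its γ-carbon (reverse-prenyl isomer). The reaction may also stall or protodebrominate at the C–Br bond that lies between Cl and the phenoxide oxygen. The fallback sets out from 2: the same twofold coupling with 2-allyl-4,4,5,5-tetramethyl-1,3,2-dioxaborolane (smaller group, no α/γ question) should give 1-[2-chloro-4-hydroxy-3,5-di(prop-2-en-1-yl)phenyl]ethan-1-one F3. Cross-metathesis with 2-methyl-2-butene (second-generation NHC–ruthenium benzylidene catalyst, CH2Cl2, 40 °C) then turns both allyl groups into prenyl groups and returns to the route at 4.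

Step 1. Bromination may occur at the enolisable acetyl group, and the second ring substitution may stall because its site lies between Cl and OH. The fallback uses no halogen handles: direct ortho-C-prenylation of the sodium phenoxide of 1 with 1-bromo-3-methylbut-2-ene in toluene (C-alkylation of a tight ion pair in a non-polar medium) leads from 1 straight to 4, bypassing 2. It is shorter but less selective, and it makes no compound outside the list (F0).

**Further compounds**
F1 | step 5 | 1-{4-[(tert-butyldimethylsilyl)oxy]-2-chloro-3,5-bis(3-methylbut-2-en-1-yl)phenyl}-3-hydroxyprop-2-en-1-one | O/C=C\C(=O)c1cc(CC=C(C)C)c(O[Si](C)(C)C(C)(C)C)c(CC=C(C)C)c1Cl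
F2 | step 5 | 7-[(tert-butyldimethylsilyl)oxy]-6,8-bis(3-methylbut-2-en-1-yl)-4H-chromen-4-one | CC(C)=CCc1cc2c(c(CC=C(C)C)c1O[Si](C)(C)C(C)(C)C)OC=CC2=O
F3 | step 2 | 1-[2-chloro-4-hydroxy-3,5-di(prop-2-en-1-yl)phenyl]ethan-1-one | CC(=O)c1cc(CC=C)c(O)c(CC=C)c1Cl
F0 | step 1 | none | none
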